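**Retrosynthetic overview**
1. The target is dotriacontan-32-olide: one 33-membered ring whose only functional group is the lactone O–C1(=O); C2–C32 are 31 unbranched CH2 groups and there is no stereocentre.
2. Enabling feature: C21–C24 sit in this heteroatom-free polymethylene arc, so they can be carried as a conjugated diyne (C21≡C22–C23≡C24) and erased by hydrogenation; a six-atom linear rod fits a 33-membered ring without strain.
3. Key disconnection: the sp–sp bond C22–C23 of diyne lactone 9, made by oxidative C–H/C–H coupling of the two terminal alkynes of ester 8; this is the only ring-forming event.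
4. Ester 8 comes from docos-21-ynoic acid 6 (C1–C22) and dec-9-yn-1-ol 7 (C23–C32).
5. Acid 6 comes from erucic acid 1 (the same C22 skeleton): bromination/double dehydrobromination to the 13-yne 4, then alkyne-zipper migration of the triple bond to the chain end.

Key step: step 4

Remark: carbon numbers are those of the parent 32-hydroxydotriacontanoic acid (C1 = lactone carbonyl carbon, C32 = OCH2); erucic acid and dec-9-yn-1-ol are taken as commercial.

**Route**

Step 1
Reactants: 1 erucic acid ((13Z)-docos-13-enoic acid)
Product: 4 behenolic acid (docos-13-ynoic acid), via threo-13,14-dibromodocosanoic acid 2 (not isolated), via potassium docos-13-ynoate 3 (not isolated)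
Conditions: Br2 (1.05 equiv), Et2O, 0 °C; evaporate; KOH (excess), n-amyl alcohol, reflux; then aq. HCl
Reagents that add atoms: none
Why: Anti addition of bromine to the Z alkene gives the racemic threo dibromide, and twofold E2 dehydrobromination with hot alcoholic KOH should give the internal alkyne (alkene-to-alkyne conversion by bromination and double dehydrohalogenation); the two stereocentres of 2 are destroyed again, and any positional alkyne isomer is harmless because step 2 moves the triple bond anyway.

Step 2
Reactants: 4 behenolic acid
Product: 6 docos-21-ynoic acid, via disodium acetylide carboxylate 5 (not isolated)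
Conditions: NaH (6 equiv), H2N(CH2)2NH2, 60 °C; then aq. HCl, 0 °C
Reagents that add atoms: none
Why: Alkyne zipper reaction: sodium 2-aminoethylamide, formed in situ, should walk the triple bond along the chain through propargyl/allenyl anions, away from the carboxylate (charge repulsion), until irreversible formation of the terminal acetylide at C22 drains the equilibrium to the chain end.

Step 3
Reactants: 6 docos-21-ynoic acid; 7 dec-9-yn-1-ol
Product: 8 dec-9-yn-1-yl docos-21-ynoate
Conditions: DCC (1.1 equiv), DMAP (0.1 equiv), CH2Cl2, 0 °C to rt
Reagents that add atoms: none
Why: Steglich esterification of an unhindered primary alcohol with an unbranched acid; the terminal alkynes are inert to carbodiimide and DMAP.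

Step 4
Reactants: 8 dec-9-yn-1-yl docos-21-ynoate
Product: 9 dotriaconta-21,23-diyn-32-olide (1-oxacyclotritriaconta-22,24-diyn-2-one)
Conditions: Cu(OAc)2 (10 equiv), pyridine/Et2O (5:1), 45 °C, 8 in Et2O added by syringe pump over 24 h (final concentration about 1 mM)
Reagents that add atoms: none
Why: Divalent copper acetate in pyridine deprotonates and cuprates both terminal alkynes of 8, and the two copper-bound alkynyl groups then couple oxidatively (two divalent copper centres are reduced to monovalent copper) to forge the sp–sp σ bond C22–C23, which closes the ring. The closest known reaction type is the Eglinton (Glaser-type) oxidative macrocyclization of α,ω-diynes, long used for large carbocycles and for macrocyclic diyne lactones. The single ring closed is the 33-membered lactone ring, formed by end-to-end (endo) coupling of the two chain termini, with all four sp carbons C21–C24 ending up inside the ring. No stereocentre is created, and the linear C20–C21≡C22–C23≡C24–C25 rod is small against a ring of this size, so no strain penalises the intramolecular path. The step needs ring closure to win over intermolecular coupling (cyclic dimer, oligomers), which slow addition into a large volume of oxidant should secure by keeping the stationary concentration of 8 very low. Chemoselectivity rests on the substrate: its only other functional group, the ester, is inert to Cu(OAc)2/pyridine, and the two alkyne termini are equivalent partners, so no cross-selectivity problem arises.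

Step 5
Reactants: 9 dotriaconta-21,23-diyn-32-olide
Product: 10 dotriacontan-32-olide (1-oxacyclotritriacontan-2-one)
Conditions: H2 (3 bar), 10% Pd/C, EtOAc/THF, 40 °C
Reagents that add atoms: none
Why: Exhaustive heterogeneous hydrogenation of the conjugated diyne (four equivalents of H2) over Pd/C should give the saturated lactone; the product has no group prone to hydrogenolysis and no stereocentre arises.

**Compound list**
1 | erucic acid, (13Z)-docos-13-enoic acid | CCCCCCCC/C=C\CCCCCCCCCCCC(=O)O | starting material
2 | threo-13,14-dibromodocosanoic acid, racemic, (13R,14R) enantiomer drawn, not isolated | CCCCCCCC[C@@H](Br)[C@H](Br)CCCCCCCCCCCC(=O)O | intermediate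
3 | potassium docos-13-ynoate, not isolated | CCCCCCCCC#CCCCCCCCCCCCC(=O)[O-].[K+] | intermediate
4 | behenolic acid, docos-13-ynoic acid | CCCCCCCCC#CCCCCCCCCCCCC(=O)O | intermediate
5 | disodium salt of docos-21-ynoic acid (C22 acetylide, C1 carboxylate), not isolated | [Na+].[Na+].[C-]#CCCCCCCCCCCCCCCCCCCCC(=O)[O-] | intermediate
6 | docos-21-ynoic acid | C#CCCCCCCCCCCCCCCCCCCCC(=O)O | intermediate
7 | dec-9-yn-1-ol | C#CCCCCCCCCO | starting material
8 | dec-9-yn-1-yl docos-21-ynoate | C#CCCCCCCCCCCCCCCCCCCCC(=O)OCCCCCCCCC#C | intermediate
9 | dotriaconta-21,23-diyn-32-olide (1-oxacyclotritriaconta-22,24-diyn-2-one) | O=C1CCCCCCCCCCCCCCCCCCCC#CC#CCCCCCCCCO1 | intermediate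
10 | dotriacontan-32-olide (1-oxacyclotritriacontan-2-one) | O=C1CCCCCCCCCCCCCCCCCCCCCCCCCCCCCCCO1 | target

Total step count: 5
Longest linear sequence: 5 steps (1 → 4 → 6 → 8 → 9 → 10)

**Steps most likely to fail**

Step 4 (key step). Intermolecular oxidative coupling may outrun ring closure, giving the cyclic dimer and linear oligomers, or coupling may become too slow at the dilution needed. The fallback forms the C22–C23 bond between two molecules and closes the ring at the ester C–O bond instead. It sets out from 6 and 7 and comes back at 9. Alcohol 7 is brominated at the alkyne terminus (NBS, AgNO3 cat., acetone) to 10-bromodec-9-yn-1-ol F1. Cadiot–Chodkiewicz cross-coupling of F1 with acid 6 (CuCl cat., NH2OH·HCl, n-BuNH2, H2O/THF, 0 °C to rt) should give 32-hydroxydotriaconta-21,23-diynoic acid F2. Yamaguchi macrolactonization (2,4,6-trichlorobenzoyl chloride, Et3N, THF; then slow addition to DMAP in toluene at reflux) should then deliver 9, which enters step 5 unchanged.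

Step 2. The triple-bond migration may stall at internal alkyne/allene mixtures, run toward the carboxylate, or be slowed by poor solubility of the dianionic soap in the diamine. The fallback builds the acid by copper-catalysed alkyl–alkyl coupling without any isomerization. It sets out from 7 and comes back at 6. Appel bromination of 7 (CBr4, PPh3, CH2Cl2) gives 10-bromodec-1-yne F3. C-silylation (LDA, THF, −78 °C; TMSCl) gives (10-bromodec-1-yn-1-yl)trimethylsilane F4. Magnesium in THF converts F4 into the Grignard reagent [10-(trimethylsilyl)dec-9-yn-1-yl]magnesium bromide F5. Coupling of F5 with commercial 12-bromododecanoic acid (pre-treated with one equivalent of MeMgCl; Li2CuCl4 cat., THF, −20 to 0 °C) should give 22-(trimethylsilyl)docos-21-ynoic acid F6. Desilylation (K2CO3, MeOH; then aq. HCl) gives 6.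

Step 1. The second dehydrobromination may remain incomplete, leaving vinyl bromides, and material may be lost in the hot alkaline medium. The fallback assembles the C22 alkyne chain by acetylide alkylation instead of alkene functionalization. It sets out from 7 and comes back at 6. The O,C-dilithio derivative of 7 (n-BuLi 2.1 equiv, THF/DMPU, −40 to 0 °C) is alkylated with 1-bromododecane to docos-9-yn-1-ol F7. Jones oxidation (CrO3, H2SO4, acetone, 0 °C) gives docos-9-ynoic acid F8. F8 then takes the place of 4 under the conditions of step 2, where the zipper should converge on the same acetylide 5 and hence on 6.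

**Further compounds**
F1 | step 4 | 10-bromodec-9-yn-1-ol | OCCCCCCCCC#CBr
F2 | step 4 | 32-hydroxydotriaconta-21,23-diynoic acid | OCCCCCCCCC#CC#CCCCCCCCCCCCCCCCCCCCC(=O)O
F3 | step 2 | 10-bromodec-1-yne | C#CCCCCCCCCBr
F4 | step 2 | (10-bromodec-1-yn-1-yl)trimethylsilane | C[Si](C)(C)C#CCCCCCCCCBr
F5 | step 2 | [10-(trimethylsilyl)dec-9-yn-1-yl]magnesium bromide | C[Si](C)(C)C#CCCCCCCCC[Mg]Br
F6 | step 2 | 22-(trimethylsilyl)docos-21-ynoic acid | C[Si](C)(C)C#CCCCCCCCCCCCCCCCCCCCC(=O)O
F7 | step 1 | docos-9-yn-1-ol | CCCCCCCCCCCCC#CCCCCCCCCO
F8 | step 1 | docos-9-ynoic acid | CCCCCCCCCCCCC#CCCCCCCCC(=O)O
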